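**Assumptions (one line each)**
- The SMILES corresponds to (3,4-dimethoxyphenyl)[(3R,4R,5S)-4-(hydroxymethyl)-5-(3,4,5-trimethoxyphenyl)oxolan-3-yl]methanone. In the ring the aryl is trans to CH2OH, and CH2OH is cis to the aroyl group.
- The route is written for the enantiomer of the Ru-TsDPEN catalyst that gives the (R)-propargylic alcohol, and hence the (S)-butenolide.
- The aryl on the ylide carbon ends up exo on the cis-fused bicycle, on steric grounds.
- Compound numbers are assigned from Step 1 onward.

**Retrosynthetic overview**
1. Magnone B comes from the diol by selective oxidation of the secondary benzylic alcohol. The diol comes from LiAlH4 opening of a cis-fused furo[3,4-c]furanone. The lactone carbonyl becomes CH2OH, and the lactone O–CH(Ar') carbon becomes the aroyl carbon.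
2. The bicyclic lactone comes from a [3+2] cycloaddition of the carbonyl ylide ArCH=O⁺–CH2⁻ (Ar = 3,4,5-trimethoxyphenyl) with (S)-5-(3,4-dimethoxyphenyl)butenolide. This step forms the THF ring and the three ring stereocenters together.
3. Order of ring formation: the butenolide ring first, then the THF ring in the cycloaddition. The lactone ring is then opened, so its only lasting role is to hold the 3,4-cis relationship and carry the chirality.
4. The butenolide comes from veratraldehyde and ethyl propiolate by alkynylation, oxidation, Noyori asymmetric transfer hydrogenation (ATH), Lindlar reduction and lactonization. The ylide precursor comes from 3,4,5-trimethoxybenzaldehyde and (trimethylsilyl)methanol.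

**Step 1**
Reactants: 1 3,4-dimethoxybenzaldehyde; 2 ethyl propiolate
Product: 3 rac-ethyl 4-(3,4-dimethoxyphenyl)-4-hydroxybut-2-ynoate
Conditions: LiHMDS (1.05 equiv), THF, –78 °C, deprotonating 2 first; then add 1; NH4Cl quench
Reagents that add atoms: none
Why: the lithium ynoate adds 1,2 to the aldehyde (alkynylation); the racemic carbinol is acceptable because Step 2 removes the stereocenter.

**Step 2**
Reactants: 3
Product: 4 ethyl 4-(3,4-dimethoxyphenyl)-4-oxobut-2-ynoate
Conditions: activated MnO2 (10 equiv), CH2Cl2, 25 °C
Reagents that add atoms: none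
Why: MnO2 selectively oxidizes the doubly activated propargylic/benzylic alcohol to the ynone (MnO2 oxidation).

**Step 3**
Reactants: 4
Product: 5 (R)-ethyl 4-(3,4-dimethoxyphenyl)-4-hydroxybut-2-ynoate
Conditions: RuCl(TsDPEN)(p-cymene) (1 mol%, its enantiomer chosen for the (R)-alcohol), HCO2H/Et3N (5:2), CH2Cl2, 25 °C
Reagents that add atoms: none (formate only supplies hydrogen)
Why: Noyori–Ikariya ATH of an aryl alkynyl ketone reduces the ketone enantioselectively (>95% ee expected) and leaves the alkyne and ester untouched.

**Step 4**
Reactants: 5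
Product: 6 (S,Z)-ethyl 4-(3,4-dimethoxyphenyl)-4-hydroxybut-2-enoate
Conditions: H2 (1 atm), Lindlar catalyst, quinoline, EtOAc, 25 °C, stopped at full conversion
Reagents that add atoms: none (hydrogen only)
Why: Lindlar syn-hydrogenation gives the cis alkene, and the carbinol stereocenter is not involved (its label changes from R to S only through CIP priorities).

**Step 5**
Reactants: 6
Product: 7 (S)-5-(3,4-dimethoxyphenyl)furan-2(5H)-one
Conditions: TsOH·H2O (5 mol%), CH2Cl2, 0 → 25 °C, 1 h
Reagents that add atoms: none (EtOH is lost)
Why: the Z geometry places OH next to the ester, so acid-catalysed lactonization occurs by acyl–O cleavage and the C–O stereocenter is retained.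

**Step 6**
Reactants: 8 3,4,5-trimethoxybenzaldehyde; 9 (trimethylsilyl)methanol (2.2 equiv)
Product: 10 3,4,5-trimethoxybenzaldehyde bis[(trimethylsilyl)methyl] acetal
Conditions: PPTS (5 mol%), 4 Å MS, CH2Cl2, 25 °C
Reagents that add atoms: none
Why: ordinary acid-catalysed acetalization.

**Step 7**
Reactants: 10; 11 acetic anhydride (1.0 equiv)
Product: 12 [(trimethylsilyl)methoxy](3,4,5-trimethoxyphenyl)methyl acetate (crude, used at once; Me3SiCH2OAc is the co-product)
Conditions: ZnCl2 (5 mol%), CH2Cl2, 0 °C, 30 min
Reagents that add atoms: acetic anhydride, CC(=O)OC(C)=O (its acetyl group)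
Why: Lewis-acid-catalysed acylative cleavage of one acetal arm gives the α-acyloxy ether (acetal/anhydride exchange).

**Step 8 (key new step)**
Reactants: 7 (1.0 equiv); 12 (2.5 equiv, added in portions)
Product: 13 (3S,3aR,6S,6aS)-3-(3,4-dimethoxyphenyl)-6-(3,4,5-trimethoxyphenyl)tetrahydrofuro[3,4-c]furan-1(3H)-one
Conditions: LiClO4 (1.0 equiv), 4 Å MS, MeCN, 40 °C, 16 h
Reagents that add atoms: none (Me3SiOAc is lost)
Why: Proposed new method: Li⁺ and the electron-rich aryl ionize 12 to the oxocarbenium ArCH=O⁺–CH2SiMe3 OAc⁻, and acetate removes Me3Si⁺ to give the non-stabilized ylide ArCH=O⁺–CH2⁻ under base-free conditions, so the acidic γ-stereocenter of 7 is not racemized; the nucleophilic CH2 terminus adds to the β-carbon of the Li⁺-activated butenolide and the resulting enolate closes onto the oxocarbenium carbon, an asynchronous suprafacial [3+2] that makes the THF ring and cis-fused lactone in one step. The ylide approaches anti to the 5-aryl group, which sets C3/C4 absolutely, and the exo aryl orientation sets C2. The closest known reactions are the azomethine-ylide [3+2] of N-(methoxymethyl)-N-(trimethylsilylmethyl)amines and Rh-carbenoid carbonyl-ylide cycloadditions; a non-stabilized aryl(methylene) carbonyl ylide made by desilylation and added to butenolides is not known, and 3,4,5-trimethoxystyrene oxide from ylide closure is the main competing path.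

**Step 9**
Reactants: 13
Product: 14 {(2S,3R,4R)-4-[(S)-(3,4-dimethoxyphenyl)(hydroxy)methyl]-2-(3,4,5-trimethoxyphenyl)oxolan-3-yl}methanol
Conditions: LiAlH4 (3 equiv), THF, 0 °C, 1 h; Fieser work-up
Reagents that add atoms: none (hydride only)
Why: hydride reduces the lactone to the diol, and at 0 °C reduction outcompetes enolization, so the α-stereocenter (C3) and the benzylic THF ether are untouched.

**Step 10**
Reactants: 14
Product: 15 Magnone B, (3,4-dimethoxyphenyl)[(3R,4R,5S)-4-(hydroxymethyl)-5-(3,4,5-trimethoxyphenyl)oxolan-3-yl]methanone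
Conditions: activated MnO2 (20 equiv), CH2Cl2, 25 °C, 24 h
Reagents that add atoms: none
Why: MnO2 oxidizes only the electron-rich secondary benzylic alcohol (the carbinol stereocenter is destroyed), leaving the primary alcohol and benzylic ether intact, and these neutral heterogeneous conditions do not epimerize the α-carbon.

**Compound list**
1 | 3,4-dimethoxybenzaldehyde | COc1ccc(C=O)cc1OC | starting material
2 | ethyl propiolate | CCOC(=O)C#C | starting material
3 | rac-ethyl 4-(3,4-dimethoxyphenyl)-4-hydroxybut-2-ynoate | CCOC(=O)C#CC(O)c1ccc(OC)c(OC)c1 | intermediate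
4 | ethyl 4-(3,4-dimethoxyphenyl)-4-oxobut-2-ynoate | CCOC(=O)C#CC(=O)c1ccc(OC)c(OC)c1 | intermediate
5 | (R)-ethyl 4-(3,4-dimethoxyphenyl)-4-hydroxybut-2-ynoate | CCOC(=O)C#C[C@H](O)c1ccc(OC)c(OC)c1 | intermediate
6 | (S,Z)-ethyl 4-(3,4-dimethoxyphenyl)-4-hydroxybut-2-enoate | CCOC(=O)/C=C\[C@H](O)c1ccc(OC)c(OC)c1 | intermediate
7 | (S)-5-(3,4-dimethoxyphenyl)furan-2(5H)-one | O=C1C=C[C@@H](c2ccc(OC)c(OC)c2)O1 | intermediate
8 | 3,4,5-trimethoxybenzaldehyde | COc1cc(C=O)cc(OC)c1OC | starting material
9 | (trimethylsilyl)methanol | C[Si](C)(C)CO | starting material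
10 | 3,4,5-trimethoxybenzaldehyde bis[(trimethylsilyl)methyl] acetal | COc1cc(cc(OC)c1OC)C(OC[Si](C)(C)C)OC[Si](C)(C)C | intermediate
11 | acetic anhydride | CC(=O)OC(C)=O | starting material (reagent)
12 | [(trimethylsilyl)methoxy](3,4,5-trimethoxyphenyl)methyl acetate | COc1cc(cc(OC)c1OC)C(OC(C)=O)OC[Si](C)(C)C | intermediate
13 | (3S,3aR,6S,6aS)-3-(3,4-dimethoxyphenyl)-6-(3,4,5-trimethoxyphenyl)tetrahydrofuro[3,4-c]furan-1(3H)-one | O=C1O[C@H](c2ccc(OC)c(OC)c2)[C@H]3CO[C@H](c4cc(OC)c(OC)c(OC)c4)[C@@H]13 | intermediate
14 | {(2S,3R,4R)-4-[(S)-(3,4-dimethoxyphenyl)(hydroxy)methyl]-2-(3,4,5-trimethoxyphenyl)oxolan-3-yl}methanol | COc1ccc(cc1OC)[C@@H](O)[C@H]2CO[C@H](c3cc(OC)c(OC)c(OC)c3)[C@H]2CO | intermediate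
15 | Magnone B | COc1ccc(C(=O)[C@H]2CO[C@H](c3cc(OC)c(OC)c(OC)c3)[C@H]2CO)cc1OC | target

**Totals**
- Total steps: 10 (Steps 1–10).
- Longest linear sequence: 8 (Steps 1, 2, 3, 4, 5, 8, 9, 10). Steps 6–7 make the ylide precursor as a two-step side branch.

**Three steps most likely to fail**
1. **Step 8 (proposed new step).** The ylide may close to the epoxide faster than it is trapped, or the regiochemistry or exo/endo aryl orientation may be wrong.
   - Fallback: a stepwise annulation with known chemistry.
     - Cuprate 1,4-addition of a (benzyloxymethyl) reagent from Bu3SnCH2OBn to 7, anti to the aryl.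
     - Hydrogenolytic debenzylation of the resulting CH2OBn group.
     - Acetalization of the CH2OH with ArCH(OMe)2.
     - LiHMDS/TMSCl, then TMSOTf, for intramolecular silyl-ketene-acetal/oxocarbenium cyclization. The tether forces the cis-fused lactone 13.
2. **Step 3 (Ru-catalysed ATH of the ynoate ketone).** Enantioselectivity may be low, or conjugate reduction or amine addition may compete.
   - Fallback: lipase kinetic resolution (CAL-B or Amano PS with vinyl acetate) of racemic 3, recycling the unwanted enantiomer by MnO2 oxidation to 4, instead of asymmetric catalysis.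
3. **Step 10 (MnO2 oxidation of the secondary benzylic alcohol in 14).** It may be sluggish or partly epimerize C4, and the primary alcohol may cyclize onto the ketone as a hemiketal.
   - Fallback: selective TBS protection of the primary alcohol, Dess–Martin oxidation, and HF·pyridine deprotection, instead of direct oxidation.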